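**Remark on the chemistry.** Atom numbers follow the target in every intermediate, whatever its systematic name: ring C1 (angelate), C2, C3 (methyl), C4 (hydroxyl), C5, C6; chain C7 (methyl), C8, C9 (acetate), C10, C11. In this numbering the target is 1R,3S,4R,6S,7R,9R. The configurations of 1, 5, 8 and 10 were re-derived from the target SMILES and agree with it, so no structure needed correcting. The design changes are a telescoped photooxygenation/rearrangement (no peroxide is isolated), a triethylsilyl group at O4, and an angeloylation without nucleophilic catalyst.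

## Structural features

The target is a monocyclic bisabolane-type sesquiterpenoid: one cyclohexane ring (C1–C6) joined at C6 to an acyclic chain C7–C11 that ends in a trisubstituted alkene. The ring carries four stereocentres in one chair: the C1 angelate, the C3 methyl and the C6 chain are equatorial, and the C4 hydroxyl is axial. C1/C6 are vicinal trans and C3/C4 are vicinal cis. The exocyclic C7 stands next to C6, and C9 sits one methylene further out, so neither is held by the ring conformation. Three oxygens are in three different states (angelate at O1, free hydroxyl at O4, acetate at O9) and must be told apart. The fragile groups are the (Z)-2-methylbut-2-enoate, which isomerises to the (E)-tiglate under nucleophilic catalysis, and the secondary allylic acetate, which ionises easily because the cation is stabilised by the C10=C11 alkene. The real difficulty is control of C7 and C9 on a flexible chain, together with differentiation of O1 from O4. The key step uses the 1,5-relationship between O1 and C9: an O1–C9 acyl bond closes the six-membered ring O1–C1–C6–C7–C8–C9, trans-fused to the carbocycle. This makes C7 a ring atom, masks O1, and delivers C9 as an acyl carbon.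

## Logic of the disconnections

**21 to 20.** The O4–Si bond is cut last. The axial hydroxyl has to stay masked while O1 and O9 are acylated, and a triethylsilyl ether is the cap that leaves under the mildest conditions. The forward step must not ionise the allylic acetate or isomerise the angelate.

**20 to 19.** The acetyl C–O bond at O9 is cut. This leaves a single free hydroxyl in 19, so the forward acylation needs no selectivity.

**19 to 18.** The C9–H bond is cut, turning the carbinol into an enone carbonyl. This removes the one stereocentre that the ring cannot control. The forward reduction must be reagent-controlled and 1,2-selective, and must spare the unsaturated ester.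

**18 to 15 and 16 (through 17).** The ester C–O bond at O1 is cut. The acid 16 is commercial. The forward acylation must reach a hindered secondary hydroxyl without Z-to-E isomerisation.

**15 to 11 and 12 (through 13 and 14).** The C9–C10 bond is cut. The lactone carbonyl of 11 is an acyl electrophile at exactly the oxidation level of the enone, and the same event frees O1 for the angelate. The forward step must stop after one addition.

**11 to 10.** The O4–Si bond is cut. In 10 the lactone holds O1, so O4 is the only hydroxyl and selectivity comes for free.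

**10 to 8 and 9.** The C8–C9 and O1–C9 bonds are cut. One ring, one carbon and the C7 stereocentre are removed, leaving an isopulegol-type diol. The forward step needs anti-Markovnikov hydrometalation, selection of O1 over O4, and C7 diastereocontrol.

**8 to 7 to 6.** The C4–H bond is cut, then the C2–H and C3–H bonds. The axial alcohol and the equatorial methyl both derive from a 2-methyl enone. The forward steps need equatorial hydride attack and a thermodynamic α-epimer.

**6 to 4 (through 5).** The C1–O and C4–O bonds are cut. Both ring oxygens come from dioxygen adding across a 1,3-diene. The forward step needs attack anti to the C6 substituent and base-induced opening toward the C4 ketone.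

**4 to 2 to 1 (through 3).** The C1=C2 double bond is traced back to a ketone at C2. The ketone 1 is a chiral-pool material that already holds C6 and the C3 methyl. The forward elimination must not disturb the doubly allylic C6–H.

## Other disconnections considered

**Alternative 1:** The cut is at both ring C–O bonds (C1–O and C4–O), leading back to the triene A1, (5R)-2-methyl-5-(prop-1-en-2-yl)cyclohexa-1,3-diene. The forward key step is the [4+2] addition of singlet oxygen across C1 and C4, anti to the isopropenyl group, to give the endoperoxide A2.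
- In its favour: one catalyst-free step installs both ring oxygens, their mutual cis relationship and the trans C1/C6 relationship, starting from a chiral-pool diene.
- Against it here: a single allylic substituent is expected to give only a moderate facial bias; ene pathways and peroxide handling add risk; and the step says nothing about C7, the C8–C9 bond, C9, or the later differentiation of the two oxygens.
- Comparison: on stereocentres per step it is the better (two against one). On bonds formed it is the equal (two each). On stereocontrol it is the weaker, since nothing like a chair-like closure directs it. On step economy the two are not rivals: the chosen plan uses this same cycloaddition as a supporting step (A1 and A2 are the same substances as 4 and 5), and a plan centred on A2 would still need a separate answer for C7.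

**Alternative 2:** The cut is at C5–C6 and C1=C2 of the ring, leading back to the aldehyde ester A3, methyl (S)-3-methyl-5-oxopentanoate, and but-3-en-2-one A4. The forward key step is an amine-catalysed Michael addition of the enamine of A3 to A4 followed by aldol condensation, giving the cyclohexenone A5.
- In its favour: C6 is set by the catalyst next to a C7 that is already in place, the route is convergent, and C9 arrives as an ester at the right oxidation level.
- Against it here: the ring arrives bare. A5 has its carbonyl at C3, no oxygen at C1 or C4 and no methyl at C3, so the trans C1 oxygen, the C3 methyl and the axial C4 hydroxyl would all have to be added afterwards, with enolate regiochemistry (C2 against C4) to control. A3 is not a chiral-pool compound, and its stereocentre may match or mismatch the catalyst.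
- Comparison: on the C6/C7 relationship it is the better, because reagent control is more predictable than substrate-controlled hydropalladation. On the C9 oxidation level it is the equal. On ring functionalisation and step count it is clearly the worse, since the chosen plan draws C3, C6 and the ring skeleton from 1 and reaches 8 in five steps.

**Alternative 3:** The cut is at C1–C6, leading back to the acyclic aldehyde A6, (3S,4R)-4-(4-methoxybenzyloxy)-3,7-dimethyloct-6-enal. The forward key step is a Lewis-acid carbonyl-ene closure of the citronellal-to-isopulegol kind, giving the cyclohexanol A7, which is the O4-protected form of 8.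
- In its favour: a concerted chair-like ene transition state sets C1 and C6 trans, no peroxide is involved, and A7 already has O1 free and O4 protected.
- Against it here: A6 needs a de novo asymmetric synthesis of the vicinal C3/C4 pair, estimated at six to eight steps. The C4 alkoxy group must sit axial in the closing chair, which weakens the all-equatorial preference of the parent case. The benzyl-type ether must survive the Lewis acid and later be removed beside the angelate and the allylic acetate.
- Comparison: on oxygen differentiation it is the better (it would save the silylation step). On predictability of the C1/C6 relationship it is the equal or the better of the photooxygenation used here. On step economy it is the worse. It replaces only the way to the substrate of the palladium step, not the lactone tether itself.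

Key step: step 6

## Route

Step 1
Reactants: 1 (R)-(−)-carvone
Product: 2 N'-[(1E,5R)-2-methyl-5-(prop-1-en-2-yl)cyclohex-2-en-1-ylidene]-4-methylbenzenesulfonohydrazide
Conditions: TsNHNH2, MeOH, rt
Reagents that add atoms: p-toluenesulfonohydrazide, Cc1ccc(cc1)S(=O)(=O)NN
Why: Hydrazone formation by condensation at the ketone; the sulfonamide nitrogen settles anti to the methyl-bearing alkene carbon, and the remote stereocentre is untouched.

Step 2
Reactants: 2 carvone tosylhydrazone
Product: 4 (5R)-2-methyl-5-(prop-1-en-2-yl)cyclohexa-1,3-diene, via dienyllithium 3 (not isolated)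
Conditions: MeLi (3 equiv), Et2O, 0 °C to rt; H2O
Reagents that add atoms: none
Why: Shapiro reaction: MeLi removes the N–H and then the only sp3 α-hydrogen (on C1, syn to the sulfonamide nitrogen); loss of sulfinate and N2 leaves 3, which water protonates to the conjugated diene. C6 is not involved, and its doubly allylic hydrogen is protected by working cold and using the volatile triene at once.

Step 3
Reactants: 4 (5R)-2-methyl-5-(prop-1-en-2-yl)cyclohexa-1,3-diene
Product: 6 (4R,5S)-4-hydroxy-2-methyl-5-(prop-1-en-2-yl)cyclohex-2-en-1-one, via endoperoxide 5 (not isolated)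
Conditions: O2, 5,10,15,20-tetraphenylporphyrin (cat.), visible light, CH2Cl2, −20 °C; then Et3N, 0 °C to rt
Reagents that add atoms: dioxygen, O=O
Why: Singlet oxygen adds by [4+2] cycloaddition across C1 and C4 of the cisoid diene on the face opposite the C6 isopropenyl group, which sets C1; the isolated 1,1-disubstituted alkene reacts far more slowly. Without isolation of 5, Et3N brings about a Kornblum–DeLaMare rearrangement by removing the C4 bridgehead hydrogen, which is flanked only by the C5 methylene whereas the C1 hydrogen is screened by the branched C6, so C4 becomes the ketone and O1 the hydroxyl.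

Step 4
Reactants: 6 (4R,5S)-4-hydroxy-2-methyl-5-(prop-1-en-2-yl)cyclohex-2-en-1-one
Product: 7 (2S,4R,5S)-4-hydroxy-2-methyl-5-(prop-1-en-2-yl)cyclohexan-1-one
Conditions: [(Ph3P)CuH]6 (0.4 equiv), H2O, THF, rt; then 1,8-diazabicyclo[5.4.0]undec-7-ene (cat.), CH2Cl2, rt
Reagents that add atoms: none
Why: Copper hydride conjugate reduction delivers hydride to C2 and leaves the isolated alkene and the free hydroxyl alone; water protonates the enolate. The base equilibration places the C3 methyl equatorial (cis to the C1 hydroxyl), the more stable α-epimer when the C1 and C6 substituents are both equatorial.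

Step 5
Reactants: 7 (2S,4R,5S)-4-hydroxy-2-methyl-5-(prop-1-en-2-yl)cyclohexan-1-one
Product: 8 (1R,2S,4R,5S)-2-methyl-5-(prop-1-en-2-yl)cyclohexane-1,4-diol
Conditions: LiBH(s-Bu)3 (2.5 equiv), THF, −78 °C; NaOH, H2O2
Reagents that add atoms: none
Why: The bulky trialkylborohydride attacks the C4 carbonyl from the equatorial direction and gives the axial alcohol cis to the equatorial C3 methyl, the selectivity established for 2-alkylcyclohexanones; one further equivalent is consumed by the C1 hydroxyl.

Step 6
Reactants: 8 (1R,2S,4R,5S)-2-methyl-5-(prop-1-en-2-yl)cyclohexane-1,4-diol; 9 carbon monoxide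
Product: 10 (4R,4aS,6R,7S,8aR)-6-hydroxy-4,7-dimethyloctahydro-2H-chromen-2-one
Conditions: PdCl2(PPh3)2 (4 mol%), SnCl2·2H2O (10 mol%), PPh3 (8 mol%), 9 (40 bar), toluene, 80 °C
Reagents that add atoms: none
Why: A palladium hydride formed from the divalent palladium precatalyst, the tin chloride hydrate and CO adds across the isopropenyl double bond with the metal on the terminal carbon C8; CO inserts into the Pd–C8 bond to form C8–C9, and the equatorial C1 hydroxyl attacks the acylpalladium carbon to form O1–C9 and regenerate the hydride. The closest known reaction type is the palladium-catalysed cyclocarbonylation (intramolecular hydroalkoxycarbonylation) of isopulegol and related trans-2-isopropenylcyclohexanols to δ-lactones. The single ring closed is the δ-lactone O1–C1–C6–C7–C8–C9, formed by 6-exo-trig attack of oxygen on the acyl carbon and trans-fused because the O1–C1 and C6–C7 bonds are both equatorial. The new stereocentre C7 is under substrate control: hydride addition is reversible, so the two C7-epimeric alkylpalladium species interconvert through the alkene, and the chair-like closure that keeps the C7 methyl equatorial (anti to C1 across the C6–C7 bond) is the lower in energy and leads to the 7R configuration of the target. The same epimer is expected from kinetic hydride delivery to the staggered allylic conformer in which C1 lies anti to the incoming metal and the C5 methylene sits beside the terminal CH2. Anti-Markovnikov regioselectivity is secured by the 1,1-disubstituted alkene, whose internal carbon would give a tertiary alkylpalladium. Selection between the two hydroxyls is secured by geometry, because the axial C4 hydroxyl lies on the ring face opposite the chain and cannot reach the acyl carbon. If the epimer ratio at C7 needs improvement, the monophosphine can be exchanged for a chelating diphosphine such as Ph2P(CH2)4PPh2.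

Step 7
Reactants: 10 (4R,4aS,6R,7S,8aR)-6-hydroxy-4,7-dimethyloctahydro-2H-chromen-2-one
Product: 11 (4R,4aS,6R,7S,8aR)-4,7-dimethyl-6-(triethylsilyloxy)octahydro-2H-chromen-2-one
Conditions: Et3SiOTf, 2,6-lutidine, CH2Cl2, −78 to 0 °C
Reagents that add atoms: triethylsilyl trifluoromethanesulfonate, CC[Si](CC)(CC)OS(=O)(=O)C(F)(F)F
Why: O-Silylation with a silyl triflate and a hindered base reaches the axial, methyl-flanked C4 hydroxyl, which is the only free hydroxyl because O1 is held in the lactone; triethylsilyl is chosen so that its final removal is mild.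

Step 8
Reactants: 11 (4R,4aS,6R,7S,8aR)-4,7-dimethyl-6-(triethylsilyloxy)octahydro-2H-chromen-2-one; 12 1-bromo-2-methylprop-1-ene
Product: 15 (6R)-6-[(1S,2R,4S,5R)-2-hydroxy-4-methyl-5-(triethylsilyloxy)cyclohexyl]-2-methylhept-2-en-4-one, via 2-methylprop-1-enyllithium 13 (not isolated), via lithium lactolate 14 (not isolated)
Conditions: 12, t-BuLi (2 equiv), Et2O, −78 °C; then 11, THF, −78 °C; AcOH, −78 °C
Reagents that add atoms: none
Why: Lithium–bromine exchange gives 13, whose 1,2-addition to the lactone carbonyl forms C9–C10; the tetrahedral lactolate 14 persists at −78 °C, which suppresses a second addition, and the cold acid quench releases the δ-hydroxy enone (in equilibrium with a little lactol). No stereocentre is formed or disturbed.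

Step 9
Reactants: 15 (6R)-6-[(1S,2R,4S,5R)-2-hydroxy-4-methyl-5-(triethylsilyloxy)cyclohexyl]-2-methylhept-2-en-4-one; 16 angelic acid
Product: 18 (1R,2S,4R,5S)-5-methyl-2-[(2R)-6-methyl-4-oxohept-5-en-2-yl]-4-(triethylsilyloxy)cyclohexyl (Z)-2-methylbut-2-enoate, via mixed anhydride 17 (not isolated)
Conditions: 16, 2,4,6-trichlorobenzoyl chloride, Et3N, toluene, rt; then 15, toluene, 80 °C
Reagents that add atoms: none
Why: Yamaguchi-type esterification: the mixed anhydride 17 acylates the secondary C1 hydroxyl at its less hindered angeloyl carbonyl, and leaving out a nucleophilic catalyst avoids the conjugate addition–elimination path that turns a (Z)-angelate into the (E)-tiglate. Acylation draws the hydroxy ketone out of its equilibrium with the lactol.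

Step 10
Reactants: 18 (1R,2S,4R,5S)-5-methyl-2-[(2R)-6-methyl-4-oxohept-5-en-2-yl]-4-(triethylsilyloxy)cyclohexyl (Z)-2-methylbut-2-enoate
Product: 19 (1R,2S,4R,5S)-2-[(2R,4R)-4-hydroxy-6-methylhept-5-en-2-yl]-5-methyl-4-(triethylsilyloxy)cyclohexyl (Z)-2-methylbut-2-enoate
Conditions: (S)-1-methyl-3,3-diphenyltetrahydro-1H,3H-pyrrolo[1,2-c][1,3,2]oxazaborole (20 mol%), catecholborane, toluene, −78 °C
Reagents that add atoms: none
Why: Corey–Bakshi–Shibata reduction: the ketone binds to the boron of the oxazaborolidine anti to its alkenyl group, which acts as the larger substituent, and the coordinated borane delivers hydride to one face, which with the (S)-catalyst gives the (9R)-alcohol. Catecholborane at low temperature reduces the enone 1,2 and leaves the angelate, the silyl ether and the alkenes alone.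

Step 11
Reactants: 19 (1R,2S,4R,5S)-2-[(2R,4R)-4-hydroxy-6-methylhept-5-en-2-yl]-5-methyl-4-(triethylsilyloxy)cyclohexyl (Z)-2-methylbut-2-enoate
Product: 20 (1R,2S,4R,5S)-2-[(2R,4R)-4-acetoxy-6-methylhept-5-en-2-yl]-5-methyl-4-(triethylsilyloxy)cyclohexyl (Z)-2-methylbut-2-enoate
Conditions: Ac2O, pyridine, 4-(dimethylamino)pyridine (cat.), CH2Cl2, 0 °C
Reagents that add atoms: acetic anhydride, CC(=O)OC(C)=O
Why: Acylation of the only free hydroxyl (the secondary allylic C9–OH) with retention at C9; the mild basic medium does not ionise the allylic system or isomerise the angelate.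

Step 12
Reactants: 20 (1R,2S,4R,5S)-2-[(2R,4R)-4-acetoxy-6-methylhept-5-en-2-yl]-5-methyl-4-(triethylsilyloxy)cyclohexyl (Z)-2-methylbut-2-enoate
Product: 21 (1R,2S,4R,5S)-2-[(2R,4R)-4-acetoxy-6-methylhept-5-en-2-yl]-4-hydroxy-5-methylcyclohexyl (Z)-2-methylbut-2-enoate
Conditions: HF·pyridine, pyridine, THF, 0 °C to rt
Reagents that add atoms: none
Why: Fluoride cleavage of the triethylsilyl ether with pyridine-buffered HF, under which the allylic acetate should not ionise and neither ester should migrate or isomerise; the product is the target.

## Compound list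

1 | (R)-(−)-carvone, (5R)-2-methyl-5-(prop-1-en-2-yl)cyclohex-2-en-1-one | CC1=CC[C@H](CC1=O)C(C)=C | starting material
2 | N'-[(1E,5R)-2-methyl-5-(prop-1-en-2-yl)cyclohex-2-en-1-ylidene]-4-methylbenzenesulfonohydrazide | CC1=CC[C@H](C/C1=N\NS(=O)(=O)c2ccc(C)cc2)C(C)=C | intermediate
3 | [(3R)-6-methyl-3-(prop-1-en-2-yl)cyclohexa-1,5-dien-1-yl]lithium (dienyllithium, not isolated) | CC1=CC[C@H](C=C1[Li])C(C)=C | intermediate
4 | (5R)-2-methyl-5-(prop-1-en-2-yl)cyclohexa-1,3-diene | CC1=CC[C@H](C=C1)C(C)=C | intermediate
5 | (1R,4R,7S)-5-methyl-7-(prop-1-en-2-yl)-2,3-dioxabicyclo[2.2.2]oct-5-ene (endoperoxide, not isolated) | O2[C@@H]1C=C(C)[C@H](O2)C[C@H]1C(C)=C | intermediate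
6 | (4R,5S)-4-hydroxy-2-methyl-5-(prop-1-en-2-yl)cyclohex-2-en-1-one | O[C@@H]1C=C(C)C(=O)C[C@H]1C(C)=C | intermediate
7 | (2S,4R,5S)-4-hydroxy-2-methyl-5-(prop-1-en-2-yl)cyclohexan-1-one | O[C@@H]1C[C@H](C)C(=O)C[C@H]1C(C)=C | intermediate
8 | (1R,2S,4R,5S)-2-methyl-5-(prop-1-en-2-yl)cyclohexane-1,4-diol | O[C@@H]1C[C@H](C)[C@H](O)C[C@H]1C(C)=C | intermediate
9 | carbon monoxide | [C-]#[O+] | starting material
10 | (4R,4aS,6R,7S,8aR)-6-hydroxy-4,7-dimethyloctahydro-2H-chromen-2-one (trans-fused δ-lactone) | O2[C@@H]1C[C@H](C)[C@H](O)C[C@H]1[C@H](C)CC2=O | intermediate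
11 | (4R,4aS,6R,7S,8aR)-4,7-dimethyl-6-(triethylsilyloxy)octahydro-2H-chromen-2-one | O2[C@@H]1C[C@H](C)[C@H](O[Si](CC)(CC)CC)C[C@H]1[C@H](C)CC2=O | intermediate
12 | 1-bromo-2-methylprop-1-ene | CC(C)=CBr | starting material
13 | 2-methylprop-1-enyllithium (not isolated) | [Li]C=C(C)C | intermediate
14 | lithium (4R,4aS,6R,7S,8aR)-4,7-dimethyl-2-(2-methylprop-1-en-1-yl)-6-(triethylsilyloxy)octahydro-2H-chromen-2-olate, either configuration at C2 (not isolated) | O2[C@@H]1C[C@H](C)[C@H](O[Si](CC)(CC)CC)C[C@H]1[C@H](C)CC2(O[Li])C=C(C)C | intermediate
15 | (6R)-6-[(1S,2R,4S,5R)-2-hydroxy-4-methyl-5-(triethylsilyloxy)cyclohexyl]-2-methylhept-2-en-4-one | O[C@@H]1C[C@H](C)[C@H](O[Si](CC)(CC)CC)C[C@H]1[C@H](C)CC(=O)C=C(C)C | intermediate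
16 | angelic acid, (Z)-2-methylbut-2-enoic acid | C/C=C(/C)C(=O)O | starting material
17 | (Z)-2-methylbut-2-enoic 2,4,6-trichlorobenzoic anhydride (not isolated) | C/C=C(/C)C(=O)OC(=O)c1c(Cl)cc(Cl)cc1Cl | intermediate
18 | (1R,2S,4R,5S)-5-methyl-2-[(2R)-6-methyl-4-oxohept-5-en-2-yl]-4-(triethylsilyloxy)cyclohexyl (Z)-2-methylbut-2-enoate | C/C=C(/C)C(=O)O[C@@H]1C[C@H](C)[C@H](O[Si](CC)(CC)CC)C[C@H]1[C@H](C)CC(=O)C=C(C)C | intermediate
19 | (1R,2S,4R,5S)-2-[(2R,4R)-4-hydroxy-6-methylhept-5-en-2-yl]-5-methyl-4-(triethylsilyloxy)cyclohexyl (Z)-2-methylbut-2-enoate | C/C=C(/C)C(=O)O[C@@H]1C[C@H](C)[C@H](O[Si](CC)(CC)CC)C[C@H]1[C@H](C)C[C@H](C=C(C)C)O | intermediate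
20 | (1R,2S,4R,5S)-2-[(2R,4R)-4-acetoxy-6-methylhept-5-en-2-yl]-5-methyl-4-(triethylsilyloxy)cyclohexyl (Z)-2-methylbut-2-enoate | C/C=C(/C)C(=O)O[C@@H]1C[C@H](C)[C@H](O[Si](CC)(CC)CC)C[C@H]1[C@H](C)C[C@H](C=C(C)C)OC(C)=O | intermediate
21 | (1R,2S,4R,5S)-2-[(2R,4R)-4-acetoxy-6-methylhept-5-en-2-yl]-4-hydroxy-5-methylcyclohexyl (Z)-2-methylbut-2-enoate (CNP0237033.1) | C/C=C(/C)C(=O)O[C@@H]1C[C@H](C)[C@H](O)C[C@H]1[C@H](C)C[C@H](C=C(C)C)OC(C)=O | target

## Step count and least certain steps

Total step count: 12. Longest linear sequence: 12 steps (1 to 21); 9, 12 and 16 enter as commercial materials.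

**Step 6 (key step).** What may go wrong: incomplete stereocontrol at C7, and migration of the double bond into the tetrasubstituted C6=C7 position through a tertiary alkylpalladium, which would also erase C6. Both follow from the reversibility of hydride addition in the acidic, tin-containing medium. Fallback: setting out from 8, rhodium-catalysed hydroformylation (Rh(acac)(CO)2, PPh3, CO/H2, toluene, 80 °C) works in a neutral medium with irreversible, strictly terminal hydride addition. The aldehyde closes onto O1 to give the lactol (4R,4aS,6R,7S,8aR)-4,7-dimethyloctahydro-2H-chromene-2,6-diol F1. Selective oxidation of the lactol hydroxyl in F1 (2,2,6,6-tetramethylpiperidin-1-oxyl, PhI(OAc)2, CH2Cl2) comes back to the route at 10. Any C7 epimer would be removed at that stage.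

**Step 3.** What may go wrong: poor facial selectivity of oxygen addition, since one allylic substituent gives only a moderate bias, compounded by competing removal of the C1 bridgehead hydrogen during the base-induced opening and by ene side reactions. Fallback: setting out from 1 and coming back at 6, with the regiochemistry fixed by construction.
- The LiN(i-Pr)2 enolate of 1 (THF, −78 °C) is hydroxylated with 2-(phenylsulfonyl)-3-phenyloxaziridine anti to the isopropenyl group, giving (5S,6S)-6-hydroxy-2-methyl-5-(prop-1-en-2-yl)cyclohex-2-en-1-one F2.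
- Silylation (t-BuMe2SiCl, imidazole, DMF) gives (5S,6S)-6-(tert-butyldimethylsilyloxy)-2-methyl-5-(prop-1-en-2-yl)cyclohex-2-en-1-one F3.
- Alkaline H2O2 (NaOH, MeOH, 0 °C) gives (1R,3S,4S,6R)-3-(tert-butyldimethylsilyloxy)-1-methyl-4-(prop-1-en-2-yl)-7-oxabicyclo[4.1.0]heptan-2-one F4; its epoxide configuration is of no consequence.
- Wharton transposition (N2H4·H2O, AcOH, MeOH) gives (1R,4R,5S)-4-(tert-butyldimethylsilyloxy)-2-methyl-5-(prop-1-en-2-yl)cyclohex-2-en-1-ol F5.
- MnO2 in CH2Cl2 gives (4R,5S)-4-(tert-butyldimethylsilyloxy)-2-methyl-5-(prop-1-en-2-yl)cyclohex-2-en-1-one F6.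
- HF·pyridine in THF returns 6.

**Step 8.** What may go wrong: a second addition of 13 after premature collapse of the lactolate, or enolisation of the lactone by the basic organolithium, giving over-addition or recovered lactone. Fallback: setting out from 11, aminolysis with MeNHOMe·HCl and AlMe3 (CH2Cl2, 0 °C) gives (3R)-3-[(1S,2R,4S,5R)-2-hydroxy-4-methyl-5-(triethylsilyloxy)cyclohexyl]-N-methoxy-N-methylbutanamide F7. Its chelated adduct with excess 2-methylprop-1-enylmagnesium bromide (THF, 0 °C) cannot add twice, and work-up comes back to the route at 15.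

**Step 9.** What may go wrong: isomerisation of the angeloyl unit to the tigloyl unit during activation, or sluggish acylation of the hindered C1 hydroxyl. Fallback: setting out from 15, esterification with 2-[bis(2,2,2-trifluoroethoxy)phosphoryl]propanoic acid (N,N'-dicyclohexylcarbodiimide, 4-(dimethylamino)pyridine, CH2Cl2) gives (1R,2S,4R,5S)-5-methyl-2-[(2R)-6-methyl-4-oxohept-5-en-2-yl]-4-(triethylsilyloxy)cyclohexyl 2-[bis(2,2,2-trifluoroethoxy)phosphoryl]propanoate F8. A Still–Gennari olefination with acetaldehyde (KN(SiMe3)2, 18-crown-6, THF, −78 °C) then builds the (Z)-trisubstituted double bond on the substrate and comes back at 18.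

**Step 10.** What may go wrong: insufficient catalyst control at C9, because the β,β-disubstituted alkenyl group and the branched alkyl chain may not differ enough in effective size. Fallback: setting out from 18, a Luche reduction (NaBH4, CeCl3·7H2O, MeOH, −40 °C) gives both carbinol epimers, which are separated. The desired epimer is 19, where the route is rejoined. The unwanted one, (1R,2S,4R,5S)-2-[(2R,4S)-4-hydroxy-6-methylhept-5-en-2-yl]-5-methyl-4-(triethylsilyloxy)cyclohexyl (Z)-2-methylbut-2-enoate F9, is oxidised back to 18 with MnO2 and recycled.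

## Further compounds

F1 | step 6 | (4R,4aS,6R,7S,8aR)-4,7-dimethyloctahydro-2H-chromene-2,6-diol (lactol, both anomers) | O2[C@@H]1C[C@H](C)[C@H](O)C[C@H]1[C@H](C)CC2O
F2 | step 3 | (5S,6S)-6-hydroxy-2-methyl-5-(prop-1-en-2-yl)cyclohex-2-en-1-one | O[C@@H]1C(=O)C(C)=CC[C@H]1C(C)=C
F3 | step 3 | (5S,6S)-6-(tert-butyldimethylsilyloxy)-2-methyl-5-(prop-1-en-2-yl)cyclohex-2-en-1-one | CC(C)(C)[Si](C)(C)O[C@@H]1C(=O)C(C)=CC[C@H]1C(C)=C
F4 | step 3 | (1R,3S,4S,6R)-3-(tert-butyldimethylsilyloxy)-1-methyl-4-(prop-1-en-2-yl)-7-oxabicyclo[4.1.0]heptan-2-one | CC(C)(C)[Si](C)(C)O[C@@H]1C(=O)[C@]2(C)O[C@@H]2C[C@H]1C(C)=C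
F5 | step 3 | (1R,4R,5S)-4-(tert-butyldimethylsilyloxy)-2-methyl-5-(prop-1-en-2-yl)cyclohex-2-en-1-ol | CC(C)(C)[Si](C)(C)O[C@@H]1C=C(C)[C@H](O)C[C@H]1C(C)=C
F6 | step 3 | (4R,5S)-4-(tert-butyldimethylsilyloxy)-2-methyl-5-(prop-1-en-2-yl)cyclohex-2-en-1-one | CC(C)(C)[Si](C)(C)O[C@@H]1C=C(C)C(=O)C[C@H]1C(C)=C
F7 | step 8 | (3R)-3-[(1S,2R,4S,5R)-2-hydroxy-4-methyl-5-(triethylsilyloxy)cyclohexyl]-N-methoxy-N-methylbutanamide | O[C@@H]1C[C@H](C)[C@H](O[Si](CC)(CC)CC)C[C@H]1[C@H](C)CC(=O)N(C)OC
F8 | step 9 | (1R,2S,4R,5S)-5-methyl-2-[(2R)-6-methyl-4-oxohept-5-en-2-yl]-4-(triethylsilyloxy)cyclohexyl 2-[bis(2,2,2-trifluoroethoxy)phosphoryl]propanoate (both epimers at the phosphonate carbon) | CC(C(=O)O[C@@H]1C[C@H](C)[C@H](O[Si](CC)(CC)CC)C[C@H]1[C@H](C)CC(=O)C=C(C)C)P(=O)(OCC(F)(F)F)OCC(F)(F)F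
F9 | step 10 | (1R,2S,4R,5S)-2-[(2R,4S)-4-hydroxy-6-methylhept-5-en-2-yl]-5-methyl-4-(triethylsilyloxy)cyclohexyl (Z)-2-methylbut-2-enoate | C/C=C(/C)C(=O)O[C@@H]1C[C@H](C)[C@H](O[Si](CC)(CC)CC)C[C@H]1[C@H](C)C[C@@H](C=C(C)C)O
A1 | alternative 1 | (5R)-2-methyl-5-(prop-1-en-2-yl)cyclohexa-1,3-diene | CC1=CC[C@H](C=C1)C(C)=C
A2 | alternative 1 | (1R,4R,7S)-5-methyl-7-(prop-1-en-2-yl)-2,3-dioxabicyclo[2.2.2]oct-5-ene | O2[C@@H]1C=C(C)[C@H](O2)C[C@H]1C(C)=C
A3 | alternative 2 | methyl (S)-3-methyl-5-oxopentanoate | O=CC[C@H](C)CC(=O)OC
A4 | alternative 2 | but-3-en-2-one | CC(=O)C=C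
A5 | alternative 2 | methyl (3R)-3-[(1S)-4-oxocyclohex-2-en-1-yl]butanoate | C1=CC(=O)CC[C@H]1[C@H](C)CC(=O)OC
A6 | alternative 3 | (3S,4R)-4-(4-methoxybenzyloxy)-3,7-dimethyloct-6-enal | O=CC[C@H](C)[C@H](OCc1ccc(OC)cc1)CC=C(C)C
A7 | alternative 3 | (1R,2S,4R,5S)-4-(4-methoxybenzyloxy)-5-methyl-2-(prop-1-en-2-yl)cyclohexan-1-ol | O[C@@H]1C[C@H](C)[C@H](OCc2ccc(OC)cc2)C[C@H]1C(C)=C
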